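(All runs are simulated on assumed constants; noise was put on by code.)

0.706 of a point of product X per point of substrate Q lost: that is the violet run between 2.50 h and 5.00 h. Dividing the rise of X by the fall of Q cancels the clock, so call this ratio S, the late yield of X per Q lost, or selectivity. The green run, at 1.4 M of Q against violet's 0.13 M, gives 0.724 from its last two readings. So X can be reckoned as S times the Q lost, and the question becomes how much Q each flask loses.

| setting | violet | green | dusk | summer | spring | winter |
|---|---|---|---|---|---|---|
| Q | 0.13 M | 1.4 M | 0.30 M | 0.10 M | 1.0 M | 0.20 M |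
| E | 180 mM (held) | 180 mM (held) | 180 mM (held) | 180 mM (held) | 180 mM (held) | 180 mM (held) |
| remark | run made earlier | run made earlier |  |  |  |  |
| time |  |  | 10 h | 10 h | 10 h | 10 h |

- violet (time / h: X / %, Q / %): 0.417: 0.2, 98.0; 1.33: 5.2, 87.1; 2.50: 16.8, 70.1; 4.00: 31.7, 48.4; 5.00: 40.3, 36.8
- green (time / h: X / %, Q / %): 0.417: 0, 98.9; 0.833: 1.4, 96.9; 1.33: 2.5, 94.4; 2.50: 6.9, 88.0; 5.00: 15.8, 75.7

(scatter of a reading: 0.3 percentage points)

- at the start none of D is dissolved
- the numbers in the tables scatter by 0.3 percentage points (one standard deviation)
- steps that have been proposed: Q + D <-> J; J -> X; J -> G; E <-> D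

- the flasks put in order of amount of X, in percent of the Q charged, best first, at 10 h (dusk / summer / spring / winter)
- the amount of X, in percent of the Q charged of the flask you put first, at 10 h
- the amount of X, in percent of the Q charged of the flask you put last, at 10 h

Ada holds that Q simply decays first order, whatever the charge. Violet's same stretch gives 0.258 /h; carried on to 10 h, it leaves 10.1% of Q, so X is near 63.4%.

Ben points to green, whose constant is 0.0602 /h, smaller than violet's. He argues that Q consumes the dissolved reagent D, which starts at none and must come from the gas E. Green lost 0.0689 M/h of Q, while violet lost less, 0.0173 M/h. Holding green's rate for 10 h, spring loses 68.9% of its Q, which gives X near 48.6%.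

I side with Ben: X falls as the charge rises, so summer, winter, dusk, spring. The forecast takes his side too, with summer > winter > dusk > spring, 65% and 41%, lower than his spring figure, and it holds that “selectivity looks independent of Q”.

The flasks give summer > winter > dusk > spring: summer 63.0%, winter 61.1%, dusk 58.7%, spring 39.9%. Ben's figure for spring is 8.7 percentage points too high: the spring flask has lost 60.2% of its Q by 10.0 h, against his 68.9%.

    Q + D ⇌ J (K = 2.91 /M, k = 0.0487 /M/min)
    J → X (k = 0.0335 /min)
    J → G (k = 0.0156 /min)
    E ⇌ D, rate k4*(csat - [D]) (kL = 0.00802 /min)

Ben wins, but Ada's view has its region: from 0.10 M to 0.30 M of Q, X moves by 4.3 points, close to her 63.4%, while spring stands 23 points below it. In spring, J turns into X 2.1 times as fast as into G at 10.0 h, and 2.1 times at 4.69 h. S times the Q lost, J set aside, gives 41.2% for spring against 39.9%, and for the neighbouring flask with 0.25 M of Q it gives 62.0% against 60.0%.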